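**Retrosynthetic overview**
- Conneotricone ⇐ its formyl analogue (ring B CH2OH carried as CHO, reduced last) ⇐ protected depsidone phthalide (two methyl ethers, one tert-butyl ester, removed by BCl3).
- Key disconnection: both lactones are cut at aryl–C(=O) and C(=O)–O, giving an iodo (ring A) bromo (ring B) diaryl ether with a free ring B phenol and a free benzylic alcohol, plus two CO.
- Feature used: each lactone carbonyl carbon sits on an arene carbon para to a ring oxygen (ring A: the carbon between C–CH3 and the ether C–O, para to C–OH; ring B: the carbon between C–OH and C–CH2O, para to the ester-oxygen carbon). Each halide can therefore be placed by para-halogenation, and each acyl has one hydroxyl in reach (phenol for the seven-membered ring, CH2OH for the five-membered ring).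
- Diaryl ether ⇐ SNAr of a ring B phenol (from 2-hydroxy-4-methoxybenzaldehyde) on 2-fluoro-3-iodo-6-methoxy-4-methylbenzaldehyde (from 3-fluoro-5-methylanisole). The ring A iodide is placed before coupling; the ring B Br and CHO are added after coupling under control of the unmasked phenol.
- Ring order: both benzene rings are bought, the ether joins them, then the seven-membered lactone and the phthalide close in that order in one flask.

Key step: step 13

Remark: 3-fluoro-5-methylanisole and 2-hydroxy-4-methoxybenzaldehyde are taken as catalogue compounds, and the ring B hydroxymethyl group is carried as a formyl group up to the last step because BCl3 would ionise a benzylic alcohol or ether.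

**Route**

Step 1
Reactants: 1 3-fluoro-5-methylanisole
Product: 2 1-fluoro-2-iodo-5-methoxy-3-methylbenzene
Conditions: NIS, CF3CO2H (0.3 equiv), MeCN, rt
Reagents that add atoms: N-iodosuccinimide (O=C1CCC(=O)N1I)
Why: Electrophilic aromatic iodination; the methoxy group is the only strong donor and should direct iodine to its para carbon (between F and CH3), as in the para-halogenation of 3-substituted anisoles, which fixes the ring A halide position before the rings are joined.

Step 2
Reactants: 2 1-fluoro-2-iodo-5-methoxy-3-methylbenzene
Product: 4 2-fluoro-3-iodo-6-methoxy-4-methylbenzaldehyde, via aryllithium 3 (not isolated)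
Conditions: LiN(iPr)2, THF, −78 °C; DMF, −78 → −20 °C; aq. HCl
Reagents that add atoms: N,N-dimethylformamide (CN(C)C=O)
Why: Directed ortho-metalation and formylation; the only acidic ring C–H is the one flanked by F and OCH3, the amide base removes it without touching the C–I bond (no hydrogen is ortho to iodine, so no halogen migration can start), and DMF traps the aryllithium as the aldehyde.

Step 3
Reactants: 5 2-hydroxy-4-methoxybenzaldehyde
Product: 6 4-methoxy-2-(methoxymethoxy)benzaldehyde
Conditions: MOMCl, iPr2NEt, CH2Cl2, 0 °C → rt
Reagents that add atoms: chloromethyl methyl ether (COCCl)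
Why: O-Alkylation of the phenol with the reactive chloromethyl ether under amine base (acetal protection), which marks the oxygen that must stay masked during ether formation.

Step 4
Reactants: 6 4-methoxy-2-(methoxymethoxy)benzaldehyde
Product: 8 4-methoxy-2-(methoxymethoxy)phenol, via aryl formate 7 (not isolated)
Conditions: mCPBA, CH2Cl2, 0 °C → rt; then K2CO3, MeOH, rt
Reagents that add atoms: 3-chloroperbenzoic acid (OOC(=O)c1cccc(Cl)c1)
Why: Baeyer–Villiger (Dakin-type) oxidation; the electron-rich 2,4-dialkoxyaryl group migrates to oxygen to give the aryl formate, and base methanolysis frees the phenol, so the two neighbouring ring B oxygens are differentiated without any selectivity question.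

Step 5
Reactants: 8 4-methoxy-2-(methoxymethoxy)phenol
Product: 9 2-hydroxy-5-methoxy-3-(methoxymethoxy)benzaldehyde
Conditions: MgCl2, Et3N, (CH2O)n, THF, reflux
Reagents that add atoms: formaldehyde, used as paraformaldehyde (C=O)
Why: Casnati–Skattebøl ortho-formylation; the magnesium phenoxide delivers formaldehyde to the single free ortho carbon and a second formaldehyde acts as hydride acceptor, as in the conversion of guaiacol-type phenols to 3-alkoxysalicylaldehydes.

Step 6
Reactants: 9 2-hydroxy-5-methoxy-3-(methoxymethoxy)benzaldehyde
Product: 10 2-(hydroxymethyl)-4-methoxy-6-(methoxymethoxy)phenol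
Conditions: NaBH4, MeOH, 0 °C
Reagents that add atoms: none
Why: Borohydride reduction of the aldehyde; it removes the only aldehyde of ring B so that the ring A aldehyde can later be oxidised alone, and acetal and aryl ethers are inert.

Step 7
Reactants: 4 2-fluoro-3-iodo-6-methoxy-4-methylbenzaldehyde; 10 2-(hydroxymethyl)-4-methoxy-6-(methoxymethoxy)phenol
Product: 11 2-[2-(hydroxymethyl)-4-methoxy-6-(methoxymethoxy)phenoxy]-3-iodo-6-methoxy-4-methylbenzaldehyde
Conditions: Cs2CO3, DMSO, 80 °C
Reagents that add atoms: none
Why: Nucleophilic aromatic substitution by addition–elimination; the phenoxide attacks the C–F carbon activated by the ortho formyl group, fluoride leaves, and the aryl iodide and the much less acidic benzylic alcohol should not take part.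

Step 8
Reactants: 11 2-[2-(hydroxymethyl)-4-methoxy-6-(methoxymethoxy)phenoxy]-3-iodo-6-methoxy-4-methylbenzaldehyde
Product: 12 2-[2-(hydroxymethyl)-4-methoxy-6-(methoxymethoxy)phenoxy]-3-iodo-6-methoxy-4-methylbenzoic acid
Conditions: NaClO2, NaH2PO4, 2-methyl-2-butene, tBuOH–THF–H2O, rt
Reagents that add atoms: sodium chlorite ([Na+].[O-]Cl=O)
Why: Pinnick oxidation; chlorous acid oxidises the hindered aldehyde to the acid while 2-methyl-2-butene removes HOCl, so the electron-rich ring B, the benzylic alcohol, the acetal and the iodide are spared.

Step 9
Reactants: 12 2-[2-(hydroxymethyl)-4-methoxy-6-(methoxymethoxy)phenoxy]-3-iodo-6-methoxy-4-methylbenzoic acid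
Product: 13 tert-butyl 2-[2-(hydroxymethyl)-4-methoxy-6-(methoxymethoxy)phenoxy]-3-iodo-6-methoxy-4-methylbenzoate
Conditions: tert-butyl 2,2,2-trichloroacetimidate, CH2Cl2–cyclohexane, rt
Reagents that add atoms: tert-butyl 2,2,2-trichloroacetimidate (CC(C)(C)OC(=N)C(Cl)(Cl)Cl)
Why: Esterification by tert-butyl transfer from the imidate, which the carboxylic acid itself protonates; without a Lewis acid the benzylic alcohol should not be alkylated, and alkylation at carboxylate oxygen avoids attack at the doubly ortho-substituted carboxyl carbon.

Step 10
Reactants: 13 tert-butyl 2-[2-(hydroxymethyl)-4-methoxy-6-(methoxymethoxy)phenoxy]-3-iodo-6-methoxy-4-methylbenzoate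
Product: 14 tert-butyl 2-[2-hydroxy-6-(hydroxymethyl)-4-methoxyphenoxy]-3-iodo-6-methoxy-4-methylbenzoate
Conditions: HCl (cat.), MeOH, 40 °C
Reagents that add atoms: none
Why: Acid-catalysed acetal exchange to methanol frees the ring B phenol; dilute acid at this temperature should leave the tert-butyl ester intact, and the benzylic alcohol has no ortho or para hydroxyl that would let it ionise.

Step 11
Reactants: 14 tert-butyl 2-[2-hydroxy-6-(hydroxymethyl)-4-methoxyphenoxy]-3-iodo-6-methoxy-4-methylbenzoate
Product: 15 tert-butyl 2-[3-bromo-6-hydroxy-2-(hydroxymethyl)-4-methoxyphenoxy]-3-iodo-6-methoxy-4-methylbenzoate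
Conditions: NBS, MeCN, −20 → 0 °C
Reagents that add atoms: N-bromosuccinimide (O=C1CCC(=O)N1Br)
Why: Electrophilic aromatic bromination; the free phenol makes ring B far more reactive than the ester- and iodine-bearing ring A, and its open para carbon (also ortho to OCH3) should be attacked in preference to the carbon squeezed between OH and OCH3.

Step 12
Reactants: 15 tert-butyl 2-[3-bromo-6-hydroxy-2-(hydroxymethyl)-4-methoxyphenoxy]-3-iodo-6-methoxy-4-methylbenzoate
Product: 16 tert-butyl 2-[3-bromo-5-formyl-6-hydroxy-2-(hydroxymethyl)-4-methoxyphenoxy]-3-iodo-6-methoxy-4-methylbenzoate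
Conditions: MgCl2, Et3N, (CH2O)n, MeCN, reflux
Reagents that add atoms: formaldehyde, used as paraformaldehyde (C=O)
Why: Casnati–Skattebøl ortho-formylation at the last free carbon of ring B, which is ortho to the phenol; the reaction is ortho-specific and tolerates esters and aryl halides, and the formyl group stands in for the hydroxymethyl group of the target.

Step 13
Reactants: 16 tert-butyl 2-[3-bromo-5-formyl-6-hydroxy-2-(hydroxymethyl)-4-methoxyphenoxy]-3-iodo-6-methoxy-4-methylbenzoate
Product: 18 protected depsidone phthalide, via bromo depsidone 17 (not isolated)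
Conditions: Pd(OAc)2 (10 mol %), Xantphos (12 mol %), CO (1 atm), Et3N, 1,4-dioxane, 60 °C then 100 °C
Reagents that add atoms: carbon monoxide ([C-]#[O+])
Why: Zerovalent palladium (formed from Pd(OAc)2, Xantphos and CO) should add first to the ring A C–I bond, CO inserts, and the aroyl palladium species is taken by the ring B phenoxide across the ether oxygen to give bromo depsidone 17, after which at 100 °C the ring B C–Br bond goes through the same cycle and its aroyl palladium species is taken by the ortho CH2OH. The reaction type is the known palladium-catalysed carbonylative lactonisation of an aryl halide that carries a tethered phenol or alcohol (phthalides from 2-halobenzyl alcohols, aryl lactones from halo aryl phenols), here run twice on one substrate. The seven-membered lactone closes by 7-exo-trig acyl substitution (C–O reductive elimination from an eight-membered aroyl aryloxo palladacycle) and the phthalide by 5-exo-trig acyl substitution (six-membered palladacycle). No stereocentre is formed. The selectivity needed is the pairing of each acyl with one hydroxyl: the ring B acyl can reach only the CH2OH (the phenol is para to it), whereas the ring A acyl could reach the phenol (seven-membered) or the CH2OH (eight-membered), and the smaller ring, the ionised ortho-formyl phenol under Et3N and the start at 60 °C, where only the iodide reacts and the neutral primary alcohol is a poor nucleophile, should secure the seven-membered closure. Both carbonyl carbons come from CO, so two aryl–carbonyl bonds, two acyl C–O bonds and two rings form in one flask.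

Step 14
Reactants: 18 protected depsidone phthalide
Product: 19 formyl depsidone acid (Conneotricone with CHO in place of CH2OH)
Conditions: BCl3, CH2Cl2, −78 °C → rt; H2O
Reagents that add atoms: none
Why: Lewis acid dealkylation; BCl3 chelates each carbonyl with its ortho methoxy oxygen (ring A ester, ring B aldehyde and phthalide) and chloride removes the methyl group, and the tert-butyl ester is cleaved by ionisation, while lactones and aldehyde should survive.

Step 15
Reactants: 19 formyl depsidone acid
Product: 20 Conneotricone
Conditions: NaBH(OAc)3, THF–AcOH, 0 °C → rt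
Reagents that add atoms: none
Why: Hydroxyl-directed aldehyde reduction with an acyloxyborohydride; the ortho phenol exchanges onto boron and delivers hydride to the formyl group, and this mild, non-basic reagent should not touch the two lactones or the carboxylic acid.

**Compound list**
1 | 3-fluoro-5-methylanisole | COc1cc(C)cc(F)c1 | starting material
2 | 1-fluoro-2-iodo-5-methoxy-3-methylbenzene | COc1cc(C)c(I)c(F)c1 | intermediate
3 | aryllithium: (2-fluoro-3-iodo-6-methoxy-4-methylphenyl)lithium | COc1cc(C)c(I)c(F)c1[Li] | intermediate
4 | 2-fluoro-3-iodo-6-methoxy-4-methylbenzaldehyde | COc1cc(C)c(I)c(F)c1C=O | intermediate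
5 | 2-hydroxy-4-methoxybenzaldehyde | COc1ccc(C=O)c(O)c1 | starting material
6 | 4-methoxy-2-(methoxymethoxy)benzaldehyde | COCOc1cc(OC)ccc1C=O | intermediate
7 | aryl formate: 4-methoxy-2-(methoxymethoxy)phenyl formate | COCOc1cc(OC)ccc1OC=O | intermediate
8 | 4-methoxy-2-(methoxymethoxy)phenol | COCOc1cc(OC)ccc1O | intermediate
9 | 2-hydroxy-5-methoxy-3-(methoxymethoxy)benzaldehyde | COCOc1cc(OC)cc(C=O)c1O | intermediate
10 | 2-(hydroxymethyl)-4-methoxy-6-(methoxymethoxy)phenol | COCOc1cc(OC)cc(CO)c1O | intermediate
11 | 2-[2-(hydroxymethyl)-4-methoxy-6-(methoxymethoxy)phenoxy]-3-iodo-6-methoxy-4-methylbenzaldehyde | Cc1cc(OC)c(C=O)c(Oc2c(CO)cc(OC)cc2OCOC)c1I | intermediate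
12 | 2-[2-(hydroxymethyl)-4-methoxy-6-(methoxymethoxy)phenoxy]-3-iodo-6-methoxy-4-methylbenzoic acid | Cc1cc(OC)c(C(=O)O)c(Oc2c(CO)cc(OC)cc2OCOC)c1I | intermediate
13 | tert-butyl 2-[2-(hydroxymethyl)-4-methoxy-6-(methoxymethoxy)phenoxy]-3-iodo-6-methoxy-4-methylbenzoate | Cc1cc(OC)c(C(=O)OC(C)(C)C)c(Oc2c(CO)cc(OC)cc2OCOC)c1I | intermediate
14 | tert-butyl 2-[2-hydroxy-6-(hydroxymethyl)-4-methoxyphenoxy]-3-iodo-6-methoxy-4-methylbenzoate | Cc1cc(OC)c(C(=O)OC(C)(C)C)c(Oc2c(CO)cc(OC)cc2O)c1I | intermediate
15 | tert-butyl 2-[3-bromo-6-hydroxy-2-(hydroxymethyl)-4-methoxyphenoxy]-3-iodo-6-methoxy-4-methylbenzoate | Cc1cc(OC)c(C(=O)OC(C)(C)C)c(Oc2c(CO)c(Br)c(OC)cc2O)c1I | intermediate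
16 | tert-butyl 2-[3-bromo-5-formyl-6-hydroxy-2-(hydroxymethyl)-4-methoxyphenoxy]-3-iodo-6-methoxy-4-methylbenzoate (carbonylation precursor) | Cc1cc(OC)c(C(=O)OC(C)(C)C)c(Oc2c(CO)c(Br)c(OC)c(C=O)c2O)c1I | intermediate
17 | bromo depsidone: seven-membered lactone closed, ring B still carrying Br and CH2OH | Cc1cc(OC)c(C(=O)OC(C)(C)C)c2c1C(=O)Oc1c(C=O)c(OC)c(Br)c(CO)c1O2 | intermediate
18 | protected depsidone phthalide: both lactones closed, ring A and ring B methyl ethers, tert-butyl ester, ring B CHO | Cc1cc(OC)c(C(=O)OC(C)(C)C)c2c1C(=O)Oc1c(C=O)c(OC)c3c(c1O2)COC3=O | intermediate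
19 | formyl depsidone acid: free phenols and carboxylic acid, ring B CHO | Cc1cc(O)c(C(=O)O)c2c1C(=O)Oc1c(C=O)c(O)c3c(c1O2)COC3=O | intermediate
20 | Conneotricone | Cc1cc(O)c(C(=O)O)c2c1C(=O)Oc1c(CO)c(O)c3c(c1O2)COC3=O | target

**Step count**
Total steps: 15. Longest linear sequence: 13 steps (steps 3–15, from 2-hydroxy-4-methoxybenzaldehyde); the ring A branch is steps 1–2.

**Steps most likely to fail**

Step 13 (key step). The ring A aroyl palladium intermediate may decay before the slow seven-membered C–O bond formation (loss of iodine to C–H, capture by the benzylic alcohol in the eight-membered mode, or intermolecular ester formation), and oxidative addition into the doubly ortho-substituted C–Br bond may stall. The fallback separates carbonylation from the seven-membered ring closure. Setting out from 16, the same catalyst (Pd(OAc)2, Xantphos, Et3N, toluene, 80–100 °C) is used with 2,4,6-trichlorophenyl formate, which releases CO and 2,4,6-trichlorophenoxide in the flask. This should close the phthalide as before and intercept the ring A aroyl palladium species intermolecularly, giving the ring A 2,4,6-trichlorophenyl ester phthalide F1. Heating F1 with DMAP and Et3N in toluene should then close the seven-membered lactone by acyl transfer to the ring B phenol, and the route is rejoined at 18.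

Step 7 (diaryl ether formation). Addition of the doubly ortho-substituted phenoxide to a C–F carbon flanked by CHO and I may be slow, and thermal self-condensation of the o-hydroxybenzyl alcohol may then compete. The fallback changes the activating group. From 4, NH2OH·HCl and HCO2Na in HCO2H at reflux should give 2-fluoro-3-iodo-6-methoxy-4-methylbenzonitrile F2 (oxime formation and dehydration). The linear cyano group activates the C–F carbon without crowding it, so substitution by the phenoxide of 10 (Cs2CO3, DMSO, 50–60 °C) should give the diaryl ether nitrile F3 at a lower temperature. iBu2AlH (toluene, −78 °C; aqueous tartaric acid work-up) then reduces the nitrile to the aldimine, which is hydrolysed to aldehyde 11, where the route is rejoined.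

Step 12 (late formylation). C–C bond formation at the carbon between OH and OCH3 of the bromophenol may be sluggish, or the free benzylic alcohol may take up formaldehyde, leaving unchanged phenol. The fallback uses a different electrophile. From 15, a Duff reaction (hexamethylenetetramine, CF3CO2H, 80 °C; then aqueous acid, which also hydrolyses any benzylic trifluoroacetate) formylates the same carbon through an iminium ion. The acid medium cleaves the tert-butyl ester, so the product is the formyl carboxylic acid F4. Re-esterification with tert-butyl 2,2,2-trichloroacetimidate under the conditions of step 9 returns to 16.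

Further compounds
F1 | step 13 | ring A 2,4,6-trichlorophenyl ester phthalide (phthalide closed, ring B phenol free) | Cc1cc(OC)c(C(=O)OC(C)(C)C)c(Oc2c(O)c(C=O)c(OC)c3c2COC3=O)c1C(=O)Oc1c(Cl)cc(Cl)cc1Cl
F2 | step 7 | 2-fluoro-3-iodo-6-methoxy-4-methylbenzonitrile | COc1cc(C)c(I)c(F)c1C#N
F3 | step 7 | diaryl ether nitrile: 2-[2-(hydroxymethyl)-4-methoxy-6-(methoxymethoxy)phenoxy]-3-iodo-6-methoxy-4-methylbenzonitrile | Cc1cc(OC)c(C#N)c(Oc2c(CO)cc(OC)cc2OCOC)c1I
F4 | step 12 | formyl carboxylic acid: 2-[3-bromo-5-formyl-6-hydroxy-2-(hydroxymethyl)-4-methoxyphenoxy]-3-iodo-6-methoxy-4-methylbenzoic acid | Cc1cc(OC)c(C(=O)O)c(Oc2c(CO)c(Br)c(OC)c(C=O)c2O)c1I
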